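**Retrosynthetic overview**

1. Target 29 comes from oxepan-3-one 26 by reagent-controlled reduction of the C3 ketone, acetylation of both hydroxyls and desilylation.
2. Key disconnection: 26 is cut at C4–C5 and O1–C7 into the acyclic α-hydroxy methyl ketone 17 and the racemic bromo vinyl epoxide 23. The oxepane is the only ring and is closed in this step.
3. Enabling feature: in the oxepane (O1, C2–C7) the sp2 carbon C6 lies between two allylic methylenes, C5 and C7, so both new ring bonds are allylic. The exocyclic C6=C8–C9H2O unit is the 1,4-opened form of a vinyl epoxide. O1–C2–C3(=O)–C4 is a 1,4-C,O-dinucleophile in which the quaternary C2 lets only C4 enolize.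
4. 17 comes from methyl (S)-2-methylglycidate 13 (C2 from the chiral pool) and the Grignard reagent 14. The side-chain stereodiad of 14 is set by Brown syn-crotylboration of 4-methylpent-3-enal 2.
5. 23 comes from 2-methylidenepropane-1,3-diol 18 by monosilylation, oxidation, Corey–Chaykovsky epoxidation, desilylation and bromination.

Key step: step 14

Remark: ring atoms are numbered O1, C2 (quaternary), C3, C4, C5, C6 (alkylidene), C7, with exocyclic C8 (=CH) and C9 (CH2O); the two stages of step 14 run in one flask without isolation and are counted as one operation. TBS = tert-butyldimethylsilyl.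

**Route**

Step 1
Reactants: 1 4-methylpent-3-en-1-ol
Product: 2 4-methylpent-3-enal
Conditions: Dess–Martin periodinane, NaHCO3, CH2Cl2, 0 °C → rt; used at once as a cold solution
Reagents that add atoms: none
Why: Buffered Dess–Martin oxidation of a primary alcohol should stop at the aldehyde and, being non-basic, should leave the β,γ-double bond out of conjugation; no stereocentre is formed.

Step 2
Reactants: 2 4-methylpent-3-enal; 3 cis-but-2-ene
Product: 8 (3R,4R)-3,7-dimethylocta-1,6-dien-4-ol, via (Z)-but-2-en-1-ylpotassium 4 (not isolated), via potassium crotyl(methoxy)diisopinocampheylborate 5 (not isolated), via (Z)-crotyldiisopinocampheylborane 6 (not isolated), via diisopinocampheylborinate ester 7 (not isolated)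
Conditions: 3, KOt-Bu, n-BuLi, THF, −78 → −45 °C; (−)-Ipc2BOMe [from (+)-α-pinene], −78 °C; BF3·OEt2; 2, −78 °C; NaOH, H2O2, 0 °C → rt
Reagents that add atoms: none
Why: Brown crotylboration through a closed chair (Zimmerman–Traxler) transition state: the Z-crotyl geometry should give the syn methyl/hydroxyl pair, and the isopinocampheyl groups from (+)-α-pinene should direct addition to the Si face of the aldehyde, setting 3R,4R.

Step 3
Reactants: 8 (3R,4R)-3,7-dimethylocta-1,6-dien-4-ol
Product: 9 tert-butyl{[(3R,4R)-3,7-dimethylocta-1,6-dien-4-yl]oxy}dimethylsilane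
Conditions: TBSCl, imidazole, DMF, rt
Reagents that add atoms: tert-butyldimethylsilyl chloride (TBSCl), CC(C)(C)[Si](C)(C)Cl
Why: Standard silylation of a secondary alcohol; no stereocentre is touched.

Step 4
Reactants: 9 tert-butyl{[(3R,4R)-3,7-dimethylocta-1,6-dien-4-yl]oxy}dimethylsilane
Product: 11 (3R,4R)-4-(TBS-oxy)-3,7-dimethyloct-6-en-1-ol, via B-alkyl-9-borabicyclononane 10 (not isolated)
Conditions: 9-BBN, THF, 0 °C → rt; NaOH, H2O2, 0 °C
Reagents that add atoms: hydrogen peroxide, OO
Why: Hydroboration–oxidation with the bulky 9-BBN should be anti-Markovnikov and should select the monosubstituted vinyl group over the trisubstituted alkene; the stereocentres are untouched.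

Step 5
Reactants: 11 (3R,4R)-4-(TBS-oxy)-3,7-dimethyloct-6-en-1-ol
Product: 12 {[(3R,4R)-1-bromo-3,7-dimethyloct-6-en-4-yl]oxy}(tert-butyl)dimethylsilane
Conditions: CBr4, PPh3, CH2Cl2, 0 °C
Reagents that add atoms: carbon tetrabromide, BrC(Br)(Br)Br
Why: Appel bromination of a primary alcohol under neutral conditions, compatible with the silyl ether and the alkene.

Step 6
Reactants: 12 {[(3R,4R)-1-bromo-3,7-dimethyloct-6-en-4-yl]oxy}(tert-butyl)dimethylsilane; 13 methyl (S)-2-methyloxirane-2-carboxylate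
Product: 15 methyl (2S,6R,7R)-7-(TBS-oxy)-2-hydroxy-2,6,10-trimethylundec-9-enoate, via alkylmagnesium bromide 14 (not isolated)
Conditions: Mg, THF, rt; then CuBr·SMe2 (10 mol %), 13, THF, −40 → −20 °C
Reagents that add atoms: none
Why: Copper-catalysed Grignard opening of a 2,2-disubstituted epoxide at its unhindered CH2 terminus should outrun addition to the ester at low temperature; the C2 stereocentre comes unchanged from the glycidate because no bond to it is broken.

Step 7
Reactants: 15 methyl (2S,6R,7R)-7-(TBS-oxy)-2-hydroxy-2,6,10-trimethylundec-9-enoate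
Product: 16 (2S,6R,7R)-7-(TBS-oxy)-2-hydroxy-N-methoxy-N,2,6,10-tetramethylundec-9-enamide
Conditions: MeNH(OMe)·HCl, AlMe3, CH2Cl2, 0 °C → rt
Reagents that add atoms: N,O-dimethylhydroxylamine hydrochloride, CNOC.Cl
Why: Weinreb amide formation from an ester with the aluminium amide made from AlMe3, which tolerates the hindered α-hydroxy ester; no stereocentre is touched.

Step 8
Reactants: 16 (2S,6R,7R)-7-(TBS-oxy)-2-hydroxy-N-methoxy-N,2,6,10-tetramethylundec-9-enamide
Product: 17 (3S,7R,8R)-8-(TBS-oxy)-3-hydroxy-3,7,11-trimethyldodec-10-en-2-one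
Conditions: MeMgBr (3 equiv), THF, 0 °C
Reagents that add atoms: methylmagnesium bromide, C[Mg]Br
Why: Grignard addition to a Weinreb amide should stop at the ketone through the chelated tetrahedral intermediate; the first equivalent turns the tertiary hydroxyl into its alkoxide.

Step 9
Reactants: 18 2-methylidenepropane-1,3-diol
Product: 19 2-[(TBS-oxy)methyl]prop-2-en-1-ol
Conditions: NaH (1 equiv), THF, 0 °C; TBSCl (1 equiv)
Reagents that add atoms: tert-butyldimethylsilyl chloride (TBSCl), CC(C)(C)[Si](C)(C)Cl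
Why: Monosilylation of a symmetrical diol through its monosodium alkoxide.

Step 10
Reactants: 19 2-[(TBS-oxy)methyl]prop-2-en-1-ol
Product: 20 2-[(TBS-oxy)methyl]prop-2-enal
Conditions: MnO2, CH2Cl2, rt
Reagents that add atoms: none
Why: MnO2 oxidation of an allylic alcohol should give the enal selectively.

Step 11
Reactants: 20 2-[(TBS-oxy)methyl]prop-2-enal
Product: 21 tert-butyl(dimethyl){[2-(oxiran-2-yl)prop-2-en-1-yl]oxy}silane (racemic)
Conditions: Me3S+ I−, KN(SiMe3)2, THF, −10 → 0 °C
Reagents that add atoms: trimethylsulfonium iodide, C[S+](C)C.[I-]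
Why: Corey–Chaykovsky epoxidation: the sulfonium ylide should add 1,2 to the enal and close to the vinyl epoxide; the new stereocentre is formed racemic, which is harmless because it becomes sp2 in step 14.

Step 12
Reactants: 21 tert-butyl(dimethyl){[2-(oxiran-2-yl)prop-2-en-1-yl]oxy}silane
Product: 22 2-(oxiran-2-yl)prop-2-en-1-ol (racemic)
Conditions: Bu4NF, THF, 0 °C
Reagents that add atoms: none
Why: Fluoride-mediated desilylation of a primary silyl ether at low temperature should leave the vinyl epoxide intact.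

Step 13
Reactants: 22 2-(oxiran-2-yl)prop-2-en-1-ol
Product: 23 2-(3-bromoprop-1-en-2-yl)oxirane (racemic)
Conditions: CBr4, PPh3, CH2Cl2, −10 °C; used as a solution
Reagents that add atoms: carbon tetrabromide, BrC(Br)(Br)Br
Why: Appel bromination should convert the primary allylic alcohol into the bromide under neutral conditions that spare the epoxide.

Step 14
Reactants: 17 (3S,7R,8R)-8-(TBS-oxy)-3-hydroxy-3,7,11-trimethyldodec-10-en-2-one; 23 2-(3-bromoprop-1-en-2-yl)oxirane
Product: 26 (2S,6E)-2-[(4R,5R)-5-(TBS-oxy)-4,8-dimethylnon-7-en-1-yl]-6-(2-hydroxyethylidene)-2-methyloxepan-3-one, via dilithium enolate-alkoxide 24 (not isolated), via vinyl-epoxide hydroxy ketone 25 (not isolated)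
Conditions: LiN(SiMe3)2 (2.2 equiv), THF, −78 °C; 23, −78 → −30 °C; AcOH (1.2 equiv); Pd(PPh3)4 (5 mol %), 0 °C → rt; one flask
Reagents that add atoms: none
Why: Proposed new method: a one-flask formal [4+3] annulation in which the dianion 24 is alkylated at C4 by the allylic bromide of 23 (C4–C5; SN2 and SN2′ give the same product), and, after neutralization, zerovalent palladium ionizes the vinyl epoxide of 25 to an η3-allyl/alkoxide zwitterion whose unsubstituted terminus C7 is attacked by the C2 tertiary hydroxyl (O1–C7), the epoxide oxygen emerging as the C9 primary alcohol. The closest known reactions are the α′-alkylation of α-hydroxy ketone dianions with allylic halides, the palladium-catalysed intramolecular 1,4-addition of alcohols to vinyl epoxides, and the attack of a nucleophile tethered to the central carbon of an η3-allyl on its terminus, as in the ring-closing half of trimethylenemethane [4+3] cycloadditions; their merger with a bifunctional vinyl-epoxide allyl bromide is not described. The oxepane is closed by seven-membered C–O bond formation in which O1 adds to C7 on the face opposite palladium while the breaking epoxide C–O bond stays outside the ring (1,4- or SN2′-type opening). No sp3 stereocentre is created; the only new stereo-element, the C6=C8 double bond, should be E because the CH2O group prefers the syn position on the allyl terminus C8, pointing away from C7 and the incoming oxygen, and the racemic epoxide centre of 23 is erased on ionization so that both epimers of 25 converge. The step needs C- before O-alkylation (only C4 can enolize because C2 is quaternary, and the enolate carbon is far more nucleophilic than the lithium alkoxide at −78 °C) and attack at C7, not C8 (both would give seven-membered rings, so the bulk of the tertiary oxygen nucleophile should decide for the CH2 terminus); C2 cannot epimerize.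

Step 15
Reactants: 26 (2S,6E)-2-[(4R,5R)-5-(TBS-oxy)-4,8-dimethylnon-7-en-1-yl]-6-(2-hydroxyethylidene)-2-methyloxepan-3-one
Product: 27 (2S,3R,6E)-2-[(4R,5R)-5-(TBS-oxy)-4,8-dimethylnon-7-en-1-yl]-6-(2-hydroxyethylidene)-2-methyloxepan-3-ol
Conditions: (S)-1-methyl-3,3-diphenyltetrahydro-1H,3H-pyrrolo[1,2-c][1,3,2]oxazaborole [(S)-Me-CBS] (0.5 equiv), catecholborane (3 equiv), toluene, −78 → −40 °C
Reagents that add atoms: none
Why: Corey–Bakshi–Shibata reduction: the oxazaborolidine should bind the ketone anti to the quaternary C2 and deliver hydride under reagent control, which for the S catalyst should give the 3R alcohol (hydroxyl cis to the C2 methyl); catecholborane at low temperature should not hydroborate the alkenes.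

Step 16
Reactants: 27 (2S,3R,6E)-2-[(4R,5R)-5-(TBS-oxy)-4,8-dimethylnon-7-en-1-yl]-6-(2-hydroxyethylidene)-2-methyloxepan-3-ol
Product: 28 (2S,3R,6E)-6-(2-acetoxyethylidene)-2-[(4R,5R)-5-(TBS-oxy)-4,8-dimethylnon-7-en-1-yl]-2-methyloxepan-3-yl acetate
Conditions: Ac2O, pyridine, 4-(dimethylamino)pyridine (cat.), CH2Cl2, rt
Reagents that add atoms: acetic anhydride, CC(=O)OC(C)=O
Why: Nucleophile-catalysed acylation should esterify both the primary allylic and the hindered secondary hydroxyl without touching the silyl ether.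

Step 17
Reactants: 28 (2S,3R,6E)-6-(2-acetoxyethylidene)-2-[(4R,5R)-5-(TBS-oxy)-4,8-dimethylnon-7-en-1-yl]-2-methyloxepan-3-yl acetate
Product: 29 (2S,3R,6E)-6-(2-acetoxyethylidene)-2-[(4R,5R)-5-hydroxy-4,8-dimethylnon-7-en-1-yl]-2-methyloxepan-3-yl acetate (target)
Conditions: HF·pyridine, THF, 0 °C → rt
Reagents that add atoms: none
Why: Fluoride cleavage of the secondary silyl ether under buffered acidic conditions should leave both acetates and the allylic system untouched.

**Compound list**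

1 | 4-methylpent-3-en-1-ol | CC(C)=CCCO | starting material
2 | 4-methylpent-3-enal | CC(C)=CCC=O | intermediate
3 | cis-but-2-ene | C/C=C\C | starting material
4 | (Z)-but-2-en-1-ylpotassium | C/C=C\[CH2-].[K+] | intermediate
5 | potassium (Z)-but-2-en-1-yl(methoxy)diisopinocampheylborate, isopinocampheyl groups from (+)-α-pinene | C/C=C\C[B-](OC)([C@@H]1C[C@@H]2C[C@H]([C@H]1C)C2(C)C)[C@@H]1C[C@@H]2C[C@H]([C@H]1C)C2(C)C.[K+] | intermediate
6 | (Z)-but-2-en-1-yldiisopinocampheylborane, isopinocampheyl groups from (+)-α-pinene | C/C=C\CB([C@@H]1C[C@@H]2C[C@H]([C@H]1C)C2(C)C)[C@@H]1C[C@@H]2C[C@H]([C@H]1C)C2(C)C | intermediate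
7 | (3R,4R)-3,7-dimethylocta-1,6-dien-4-yl diisopinocampheylborinate | C=C[C@@H](C)[C@H](OB([C@@H]1C[C@@H]2C[C@H]([C@H]1C)C2(C)C)[C@@H]1C[C@@H]2C[C@H]([C@H]1C)C2(C)C)CC=C(C)C | intermediate
8 | (3R,4R)-3,7-dimethylocta-1,6-dien-4-ol | C=C[C@@H](C)[C@H](O)CC=C(C)C | intermediate
9 | tert-butyl{[(3R,4R)-3,7-dimethylocta-1,6-dien-4-yl]oxy}dimethylsilane | C=C[C@@H](C)[C@H](O[Si](C)(C)C(C)(C)C)CC=C(C)C | intermediate
10 | 9-[(3R,4R)-4-(TBS-oxy)-3,7-dimethyloct-6-en-1-yl]-9-borabicyclo[3.3.1]nonane | C1CC2CCCC(C1)B2CC[C@@H](C)[C@H](O[Si](C)(C)C(C)(C)C)CC=C(C)C | intermediate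
11 | (3R,4R)-4-(TBS-oxy)-3,7-dimethyloct-6-en-1-ol | OCC[C@@H](C)[C@H](O[Si](C)(C)C(C)(C)C)CC=C(C)C | intermediate
12 | {[(3R,4R)-1-bromo-3,7-dimethyloct-6-en-4-yl]oxy}(tert-butyl)dimethylsilane | BrCC[C@@H](C)[C@H](O[Si](C)(C)C(C)(C)C)CC=C(C)C | intermediate
13 | methyl (S)-2-methyloxirane-2-carboxylate | COC(=O)[C@]1(C)CO1 | starting material
14 | [(3R,4R)-4-(TBS-oxy)-3,7-dimethyloct-6-en-1-yl]magnesium bromide | Br[Mg]CC[C@@H](C)[C@H](O[Si](C)(C)C(C)(C)C)CC=C(C)C | intermediate
15 | methyl (2S,6R,7R)-7-(TBS-oxy)-2-hydroxy-2,6,10-trimethylundec-9-enoate | COC(=O)[C@@](C)(O)CCC[C@@H](C)[C@H](O[Si](C)(C)C(C)(C)C)CC=C(C)C | intermediate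
16 | (2S,6R,7R)-7-(TBS-oxy)-2-hydroxy-N-methoxy-N,2,6,10-tetramethylundec-9-enamide | CON(C)C(=O)[C@@](C)(O)CCC[C@@H](C)[C@H](O[Si](C)(C)C(C)(C)C)CC=C(C)C | intermediate
17 | (3S,7R,8R)-8-(TBS-oxy)-3-hydroxy-3,7,11-trimethyldodec-10-en-2-one | CC(=O)[C@@](C)(O)CCC[C@@H](C)[C@H](O[Si](C)(C)C(C)(C)C)CC=C(C)C | intermediate
18 | 2-methylidenepropane-1,3-diol | C=C(CO)CO | starting material
19 | 2-[(TBS-oxy)methyl]prop-2-en-1-ol | C=C(CO)CO[Si](C)(C)C(C)(C)C | intermediate
20 | 2-[(TBS-oxy)methyl]prop-2-enal | C=C(C=O)CO[Si](C)(C)C(C)(C)C | intermediate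
21 | tert-butyl(dimethyl){[2-(oxiran-2-yl)prop-2-en-1-yl]oxy}silane, racemic | C=C(CO[Si](C)(C)C(C)(C)C)C1CO1 | intermediate
22 | 2-(oxiran-2-yl)prop-2-en-1-ol, racemic | C=C(CO)C1CO1 | intermediate
23 | 2-(3-bromoprop-1-en-2-yl)oxirane, racemic | C=C(CBr)C1CO1 | intermediate
24 | dilithium enolate-alkoxide of 17 | [Li]OC(=C)[C@@](C)(O[Li])CCC[C@@H](C)[C@H](O[Si](C)(C)C(C)(C)C)CC=C(C)C | intermediate
25 | (6S,10R,11R)-11-(TBS-oxy)-6-hydroxy-6,10,14-trimethyl-2-(oxiran-2-yl)pentadeca-1,13-dien-5-one, both epimers at the oxirane carbon | C=C(CCC(=O)[C@@](C)(O)CCC[C@@H](C)[C@H](O[Si](C)(C)C(C)(C)C)CC=C(C)C)C1CO1 | intermediate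
26 | (2S,6E)-2-[(4R,5R)-5-(TBS-oxy)-4,8-dimethylnon-7-en-1-yl]-6-(2-hydroxyethylidene)-2-methyloxepan-3-one | OC/C=C1\CCC(=O)[C@](C)(CCC[C@@H](C)[C@H](O[Si](C)(C)C(C)(C)C)CC=C(C)C)OC1 | intermediate
27 | (2S,3R,6E)-2-[(4R,5R)-5-(TBS-oxy)-4,8-dimethylnon-7-en-1-yl]-6-(2-hydroxyethylidene)-2-methyloxepan-3-ol | OC/C=C1\CC[C@@H](O)[C@](C)(CCC[C@@H](C)[C@H](O[Si](C)(C)C(C)(C)C)CC=C(C)C)OC1 | intermediate
28 | (2S,3R,6E)-6-(2-acetoxyethylidene)-2-[(4R,5R)-5-(TBS-oxy)-4,8-dimethylnon-7-en-1-yl]-2-methyloxepan-3-yl acetate | CC(=O)OC/C=C1\CC[C@@H](OC(C)=O)[C@](C)(CCC[C@@H](C)[C@H](O[Si](C)(C)C(C)(C)C)CC=C(C)C)OC1 | intermediate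
29 | (2S,3R,6E)-6-(2-acetoxyethylidene)-2-[(4R,5R)-5-hydroxy-4,8-dimethylnon-7-en-1-yl]-2-methyloxepan-3-yl acetate | CC(=O)OC/C=C1\CC[C@@H](OC(C)=O)[C@](C)(CCC[C@@H](C)[C@H](O)CC=C(C)C)OC1 | target

**Step count and risks**

Total step count: 17. Longest linear sequence: 12 steps (steps 1–8 and 14–17); steps 9–13 make the C5 reagent 23.

Steps most likely to fail:

1. Step 14 (Proposed new method). What may go wrong:
   - attack of the tertiary hydroxyl at the substituted allyl terminus C8 instead of C7;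
   - syn/anti equilibration of the η3-allyl leading to the Z alkene;
   - isomerization of the vinyl epoxide to an enal by hydride shift before ring closure;
   - double alkylation at C4 in the first stage.

   Fallback (known chemistry, from 17, rejoining at 27): the classical 6-oxo-oxepane/olefination sequence. The dianion of 17 is alkylated with 3-bromo-2-methoxyprop-1-ene to the enol ether (6S,10R,11R)-11-(TBS-oxy)-6-hydroxy-2-methoxy-6,10,14-trimethylpentadeca-1,13-dien-5-one F1. NBS in aqueous THF at 0 °C converts the enol ether into the bromomethyl ketone (6S,10R,11R)-1-bromo-11-(TBS-oxy)-6-hydroxy-6,10,14-trimethylpentadec-13-ene-2,5-dione F2. Ag2O in CH2Cl2 closes the ring by O-alkylation of the tertiary hydroxyl to (2S)-2-[(4R,5R)-5-(TBS-oxy)-4,8-dimethylnon-7-en-1-yl]-2-methyloxepane-3,6-dione F3. Horner–Wadsworth–Emmons olefination of the less hindered C6 ketone with triethyl phosphonoacetate and NaH should give a mixture of geometric isomers, from which ethyl (E)-[(2S)-2-[(4R,5R)-5-(TBS-oxy)-4,8-dimethylnon-7-en-1-yl]-2-methyl-3-oxooxepan-6-ylidene]acetate F4 is separated by chromatography. Reduction as in step 15 gives ethyl (E)-[(2S,3R)-2-[(4R,5R)-5-(TBS-oxy)-4,8-dimethylnon-7-en-1-yl]-3-hydroxy-2-methyloxepan-6-ylidene]acetate F5, and i-Bu2AlH reduces the ester to 27.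

2. Step 15. What may go wrong: poor facial selectivity if the conformational bias of the 2,2-disubstituted oxepanone opposes the catalyst, and partial consumption of the borane by the free primary hydroxyl.

   Fallback (from 26, rejoining at 28): substrate control plus inversion. Reduction with LiBH(s-Bu)3 at −78 °C is used if it favours the C3 epimer (2S,3S,6E)-2-[(4R,5R)-5-(TBS-oxy)-4,8-dimethylnon-7-en-1-yl]-6-(2-hydroxyethylidene)-2-methyloxepan-3-ol F6. A Mitsunobu reaction with acetic acid (PPh3, diisopropyl azodicarboxylate) then acetylates the primary hydroxyl and esterifies C3 with inversion, giving 28 directly.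

3. Step 6. What may go wrong: addition of the Grignard reagent to the ester carbonyl of 13 in competition with epoxide opening, and opening of the epoxide by bromide.

   Fallback (from 14, rejoining at 17): an ester-free epoxide. (R)-2-methylglycidol (OC[C@]1(C)CO1), first deprotonated with MeMgBr, is opened by 14 under CuBr·SMe2 catalysis to (2S,6R,7R)-7-(TBS-oxy)-2,6,10-trimethylundec-9-ene-1,2-diol F7. SO3·pyridine/DMSO/Et3N oxidizes the primary hydroxyl to (2S,6R,7R)-7-(TBS-oxy)-2-hydroxy-2,6,10-trimethylundec-9-enal F8. MeMgBr adds to give (3S,7R,8R)-8-(TBS-oxy)-3,7,11-trimethyldodec-10-ene-2,3-diol F9 as a mixture of C2 epimers, and Dess–Martin oxidation of the secondary hydroxyl gives 17.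

**Further compounds**

F1 | step 14 | (6S,10R,11R)-11-(TBS-oxy)-6-hydroxy-2-methoxy-6,10,14-trimethylpentadeca-1,13-dien-5-one | COC(=C)CCC(=O)[C@@](C)(O)CCC[C@@H](C)[C@H](O[Si](C)(C)C(C)(C)C)CC=C(C)C
F2 | step 14 | (6S,10R,11R)-1-bromo-11-(TBS-oxy)-6-hydroxy-6,10,14-trimethylpentadec-13-ene-2,5-dione | BrCC(=O)CCC(=O)[C@@](C)(O)CCC[C@@H](C)[C@H](O[Si](C)(C)C(C)(C)C)CC=C(C)C
F3 | step 14 | (2S)-2-[(4R,5R)-5-(TBS-oxy)-4,8-dimethylnon-7-en-1-yl]-2-methyloxepane-3,6-dione | O=C1CCC(=O)[C@](C)(CCC[C@@H](C)[C@H](O[Si](C)(C)C(C)(C)C)CC=C(C)C)OC1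
F4 | step 14 | ethyl (E)-[(2S)-2-[(4R,5R)-5-(TBS-oxy)-4,8-dimethylnon-7-en-1-yl]-2-methyl-3-oxooxepan-6-ylidene]acetate | CCOC(=O)/C=C1\CCC(=O)[C@](C)(CCC[C@@H](C)[C@H](O[Si](C)(C)C(C)(C)C)CC=C(C)C)OC1
F5 | step 14 | ethyl (E)-[(2S,3R)-2-[(4R,5R)-5-(TBS-oxy)-4,8-dimethylnon-7-en-1-yl]-3-hydroxy-2-methyloxepan-6-ylidene]acetate | CCOC(=O)/C=C1\CC[C@@H](O)[C@](C)(CCC[C@@H](C)[C@H](O[Si](C)(C)C(C)(C)C)CC=C(C)C)OC1
F6 | step 15 | (2S,3S,6E)-2-[(4R,5R)-5-(TBS-oxy)-4,8-dimethylnon-7-en-1-yl]-6-(2-hydroxyethylidene)-2-methyloxepan-3-ol | OC/C=C1\CC[C@H](O)[C@](C)(CCC[C@@H](C)[C@H](O[Si](C)(C)C(C)(C)C)CC=C(C)C)OC1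
F7 | step 6 | (2S,6R,7R)-7-(TBS-oxy)-2,6,10-trimethylundec-9-ene-1,2-diol | OC[C@@](C)(O)CCC[C@@H](C)[C@H](O[Si](C)(C)C(C)(C)C)CC=C(C)C
F8 | step 6 | (2S,6R,7R)-7-(TBS-oxy)-2-hydroxy-2,6,10-trimethylundec-9-enal | O=C[C@@](C)(O)CCC[C@@H](C)[C@H](O[Si](C)(C)C(C)(C)C)CC=C(C)C
F9 | step 6 | (3S,7R,8R)-8-(TBS-oxy)-3,7,11-trimethyldodec-10-ene-2,3-diol, C2 epimers | CC(O)[C@@](C)(O)CCC[C@@H](C)[C@H](O[Si](C)(C)C(C)(C)C)CC=C(C)C
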